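## Retrosynthetic overview

- **Feature:** ring A (C1–C5, C10) carries three stereocentres: C4 (axial C19H2–O, equatorial C18), C5 (H α) and C10 (axial C20). This is ring A of (+)-podocarpic acid. In ring B, the C8–C9 bond joins a carbon that can be a ketone (C8, later C8=C17) to the chain-bearing C9.
- **Endgame disconnections:** O–Si at C13, the C19 tiglate (from tiglic acid), and C8=C17 (Wittig methylenation of the 17-nor-8-ketone).
- **Key disconnection C8–C9:** 6-exo-trig addition of a C8 acyl radical (from the Se-phenyl selenoester) to C9 of a Z C9=C11 olefin. Ring A is bought; ring B is the only ring formed.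
- **C9=C11:** Wittig reaction of the C10-formyl seco ester. That ester comes from RuO4 excision of aromatic ring C (C11–C14 burnt off, C8 and C9 left as CO2H), and the two acids are told apart by their different crowding.
- **Ylide C11–C16 from (R)-linalool (C13 bought):** the ylide carbon C11 is linalool C5, so four carbons must go. Three leave as acetone by ozonolysis and linalool C6 leaves as CO2 by decarboxylative iodination. Simple cleavage alone would leave the chain one CH2 too long.

Key step: step 16

Assumption: podocarpane/labdane numbering is kept for every terpenoid compound, the seco compounds and the C11–C16 fragment included, and commercial (−)-linalool is taken as the (R) enantiomer of high enantiomeric purity, its minor enantiomer ending as a separable 13-epimer after step 13.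

## Route

Step 1
Reactants: 1 (+)-podocarpic acid
Product: 2 methyl 12-methoxypodocarpa-8,11,13-trien-19-oate
Conditions: MeI, K2CO3, DMF, 25 °C
Reagents that add atoms: iodomethane, CI
Why: Williamson-type O-alkylation in which the phenoxide and the crowded axial C19 carboxylate both attack MeI through oxygen, so the hindrance at C4 plays no part and no stereocentre is touched.

Step 2
Reactants: 2 methyl 12-methoxypodocarpa-8,11,13-trien-19-oate
Product: 3 12-methoxypodocarpa-8,11,13-trien-19-ol
Conditions: LiAlH4, THF, reflux
Reagents that add atoms: none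
Why: Hydride reduction of an ester, for which LiAlH4 at reflux is small and strong enough to reach the axial C19 ester while the anisole ring stays inert.

Step 3
Reactants: 3 12-methoxypodocarpa-8,11,13-trien-19-ol
Product: 4 12-methoxypodocarpa-8,11,13-trien-19-yl pivalate
Conditions: PivCl, pyridine, DMAP (10 mol %), CH2Cl2, 40 °C
Reagents that add atoms: pivaloyl chloride, CC(C)(C)C(=O)Cl
Why: DMAP-catalysed acylation that installs an ester able to stand RuO4, borane, ylides, hydroxide and radicals, which the electron-poor olefin of a tiglate could not do.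

Step 4
Reactants: 4 12-methoxypodocarpa-8,11,13-trien-19-yl pivalate
Product: 5 19-pivaloyloxy-11,12,13,14-tetranor-8,9-secopodocarpane-8,9-dioic acid (cyclohexane ring A; C10 bears CO2H = C9 and the β-methyl, C5 bears α-H and CH2CH2CO2H = C6–C8, C4 bears β-CH2OPiv and α-methyl)
Conditions: RuCl3 hydrate (5 mol %), NaIO4 (excess), EtOAc/MeCN/H2O, 25 °C
Reagents that add atoms: sodium periodate, [Na+].[O-]I(=O)(=O)=O; water, O
Why: RuO4-catalysed oxidative degradation of an arene, known for ring-A aromatic steroids, in which the electron-rich anisole ring is consumed down to the two ring carbons bound to sp3 carbon, so C8 and C9 remain as carboxyl groups and C4, C5 and C10 are untouched.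

Step 5
Reactants: 5 19-pivaloyloxy-11,12,13,14-tetranor-8,9-secopodocarpane-8,9-dioic acid
Product: 6 the 8-methyl ester of 5 with the C9 acid free
Conditions: MeOH, H2SO4 (5 mol %), 25 °C
Reagents that add atoms: methanol, CO
Why: Fischer esterification under kinetic control, in which the primary-alkyl C8 acid reacts at room temperature whereas the C9 acid on quaternary C10 cannot build its tetrahedral intermediate at a useful rate.

Step 6
Reactants: 6 the 8-methyl ester 9-acid
Product: 7 methyl 9-hydroxy-19-pivaloyloxy-11,12,13,14-tetranor-8,9-secopodocarpan-8-oate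
Conditions: BH3·THF, THF, 0 → 25 °C; aqueous work-up
Reagents that add atoms: none
Why: Chemoselective borane reduction of a carboxylic acid through its acyloxyborane, which leaves the methyl ester and the pivalate unchanged.

Step 7
Reactants: 7 the C9 alcohol
Product: 8 methyl 9-oxo-19-pivaloyloxy-11,12,13,14-tetranor-8,9-secopodocarpan-8-oate (C10-formyl compound)
Conditions: Dess–Martin periodinane, CH2Cl2, 25 °C
Reagents that add atoms: none
Why: Dess–Martin oxidation of a neopentyl-type primary alcohol to an aldehyde that has no α-hydrogen and therefore can neither enolise nor epimerise.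

Step 8
Reactants: 9 (R)-(−)-linalool
Product: 10 (R)-linalool triethylsilyl ether
Conditions: TESOTf, 2,6-lutidine, CH2Cl2, −78 → 0 °C
Reagents that add atoms: triethylsilyl triflate, CC[Si](CC)(CC)OS(=O)(=O)C(F)(F)F
Why: Silylation of a tertiary alcohol with a silyl triflate under buffered conditions, in which the C–O bond of the bought stereocentre (later C13) is never broken.

Step 9
Reactants: 10 (R)-linalool triethylsilyl ether
Product: 12 (R)-4-methyl-4-(triethylsilyloxy)hex-5-enal, via secondary ozonide 11 (not isolated)
Conditions: O3, Sudan Red 7B (indicator), CH2Cl2, −78 °C; then PPh3, −78 → 25 °C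
Reagents that add atoms: ozone, [O-][O+]=O
Why: Chemoselective ozonolysis in which the electron-rich trisubstituted olefin reacts well ahead of the vinyl group, the latter being deactivated by the allylic oxygen and shielded by the quaternary carbon, with the dye marking the end-point.

Step 10
Reactants: 12 (R)-4-methyl-4-(triethylsilyloxy)hex-5-enal
Product: 13 (R)-4-methyl-4-(triethylsilyloxy)hex-5-enoic acid
Conditions: NaClO2, NaH2PO4, 2-methylbut-2-ene, t-BuOH/H2O, 0 → 25 °C
Reagents that add atoms: sodium chlorite, [Na+].[O-]Cl=O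
Why: Pinnick oxidation at a buffered pH that a tertiary triethylsilyl ether tolerates, with the added olefin taking up the hypochlorous acid before it can reach the vinyl group.

Step 11
Reactants: 13 (R)-4-methyl-4-(triethylsilyloxy)hex-5-enoic acid
Product: 15 (R)-5-iodo-3-methyl-3-(triethylsilyloxy)pent-1-ene, via O-acyl thiohydroxamate 14 (not isolated)
Conditions: 1-hydroxypyridine-2(1H)-thione, DCC, CH2Cl2, 0 °C, dark; then CHI3, PhH, tungsten lamp, 70 °C
Reagents that add atoms: iodoform, IC(I)I
Why: Barton decarboxylative iodination, which expels the surplus carbon (linalool C6) as CO2 and traps the primary C11 radical with iodine faster than this pent-4-enyl-type radical could close on the vinyl group.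

Step 12
Reactants: 15 (R)-5-iodo-3-methyl-3-(triethylsilyloxy)pent-1-ene
Product: 16 (R)-[3-methyl-3-(triethylsilyloxy)pent-4-en-1-yl]triphenylphosphonium iodide
Conditions: PPh3, MeCN, 80 °C
Reagents that add atoms: triphenylphosphine, c1ccc(cc1)P(c1ccccc1)c1ccccc1
Why: SN2 quaternisation of triphenylphosphine by an unhindered primary iodide under neutral conditions that leave the silyl ether in place.

Step 13
Reactants: 16 the phosphonium iodide; 8 the C10-formyl seco ester
Product: 18 methyl (9Z,13R)-19-pivaloyloxy-13-(triethylsilyloxy)-17-nor-8,9-secolabda-9(11),14-dien-8-oate, via phosphonium ylide 17 (not isolated)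
Conditions: NaN(SiMe3)2, THF, −78 → 0 °C; then 8, −78 → 25 °C
Reagents that add atoms: none
Why: Lithium-free Wittig olefination of a non-stabilised ylide, which should give the Z C9=C11 olefin by kinetic formation of the cis-oxaphosphetane, helped by an aldehyde that cannot enolise and a γ-silyloxy ylide that has no β-leaving group.

Step 14
Reactants: 18 the Z-olefin methyl ester
Product: 19 (9Z,13R)-19-pivaloyloxy-13-(triethylsilyloxy)-17-nor-8,9-secolabda-9(11),14-dien-8-oic acid
Conditions: LiOH, THF/MeOH/H2O, 25 °C; then dilute HCl to pH 4–5, 0 °C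
Reagents that add atoms: lithium hydroxide, [Li+].[OH-]
Why: Saponification that picks the unhindered C8 methyl ester over the pivalate of a neopentyl-type alcohol, the tertiary silyl ether being stable to base.

Step 15
Reactants: 19 the C8 acid
Product: 20 Se-phenyl (9Z,13R)-19-pivaloyloxy-13-(triethylsilyloxy)-17-nor-8,9-secolabda-9(11),14-diene-8-selenoate
Conditions: (PhSe)2, Bu3P, CH2Cl2, 25 °C
Reagents that add atoms: diphenyl diselenide, c1ccc(cc1)[Se][Se]c1ccccc1
Why: Phosphine/diselenide redox condensation through an acyloxyphosphonium ion, a neutral selenoesterification that spares the silyl ether and both olefins.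

Step 16
Reactants: 20 the Se-phenyl selenoester
Product: 23 (13R)-19-pivaloyloxy-13-(triethylsilyloxy)-17-norlabd-14-en-8-one, via C8 acyl radical 21 (not isolated), via C11 alkyl radical 22 (not isolated)
Conditions: Bu3SnH (1.3 equiv) and AIBN (0.2 equiv) by syringe pump over 6 h, degassed PhH (0.01 M), 80 °C; then crude product, DBU (0.2 equiv), PhMe, 25 °C
Reagents that add atoms: none
Why: The stannyl radical attacks selenium of 20 and releases the acyl radical 21, which adds to C9 of the C9=C11 olefin to form the C8–C9 bond, and the secondary radical 22 then takes hydrogen from the stannane and carries the chain. The closest known reaction type is the tin hydride cyclisation of hept-6-enoyl radicals from Se-phenyl selenoesters onto unactivated 1,2-disubstituted olefins, where the alkyl group on the far olefin carbon steers the closure to the exo mode. Ring B closes 6-exo-trig through a chair-like transition state built on the ring A chair, whose C5 arm and C10 alkenyl arm are trans-diequatorial and so already gauche to each other. C9 is the only new stereocentre: allylic 1,3-strain between C12 of the Z olefin and quaternary C10 holds the rotamer with C9=C11 anti to C10–C5, so C11 should end up equatorial (β, H-9 α), and because C9 lies α to the new ketone the DBU treatment drains any 9-epimer into this more stable isomer. The step needs 6-exo over 7-endo closure, cyclisation ahead of reduction of 21 and ahead of CO loss, and capture of 22 before it attacks the C8 carbonyl in a Dowd–Beckwith-type ring expansion; the same rotamer keeps C11 out of reach of C8, acyl radicals take hydrogen from stannane comparatively slowly, acyl radicals on primary carbon lose CO slowly, and a stannane level held low but not vanishing serves both ends. The C14=C15 vinyl group can be reached from C11 only by 4-exo or 5-endo closure and should stay untouched.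

Step 17
Reactants: 23 the 17-nor-8-ketone
Product: 24 (13R)-19-pivaloyloxy-13-(triethylsilyloxy)labda-8(17),14-diene
Conditions: Ph3PCH3Br, KOtBu, THF, 25 → 65 °C
Reagents that add atoms: methyltriphenylphosphonium bromide, C[P+](c1ccccc1)(c1ccccc1)c1ccccc1.[Br-]
Why: Wittig methylenation, well known for 8-oxo-17-norlabdanes, in which the basic medium can only hold C9 in its equatorial configuration and the crowded pivalate is not attacked.

Step 18
Reactants: 24 the 8(17)-methylene pivalate
Product: 25 (13R)-13-(triethylsilyloxy)labda-8(17),14-dien-19-ol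
Conditions: LiAlH4, Et2O, 0 → 25 °C
Reagents that add atoms: none
Why: Reductive ester cleavage by hydride, which removes the pivalate without the strong base or acid that hydrolysis of so hindered an ester would need and leaves olefins and silyl ether alone.

Step 19
Reactants: 25 the C19 alcohol; 26 tiglic acid
Product: 28 (13R)-13-(triethylsilyloxy)labda-8(17),14-dien-19-yl tiglate, via mixed anhydride 27 (not isolated)
Conditions: 26, 2,4,6-trichlorobenzoyl chloride, Et3N, PhMe, 25 °C; then 25, DMAP, PhMe, 60 °C
Reagents that add atoms: none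
Why: Yamaguchi esterification, in which DMAP attacks the less crowded tigloyl carbonyl of 27 and delivers an acylpyridinium ion reactive enough for the axial neopentyl-type alcohol, with the E geometry bought in tiglic acid being the stable one.

Step 20
Reactants: 28 the silyl-protected tiglate
Product: 29 (13R)-13-hydroxylabda-8(17),14-dien-19-yl (E)-2-methylbut-2-enoate (target CNP0313179.1)
Conditions: Bu4NF, AcOH (1:1), THF, 25 °C
Reagents that add atoms: none
Why: Fluoride-driven desilylation buffered with acetic acid, which avoids both ionisation of the tertiary allylic alcohol and base attack on the tiglate and breaks only the O–Si bond, so C13 keeps its configuration.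

## Compound list

1 | (+)-podocarpic acid | C[C@]1(C(=O)O)CCC[C@]2(C)c3cc(O)ccc3CC[C@@H]12 | starting material
2 | methyl 12-methoxypodocarpa-8,11,13-trien-19-oate | C[C@]1(C(=O)OC)CCC[C@]2(C)c3cc(OC)ccc3CC[C@@H]12 | intermediate
3 | 12-methoxypodocarpa-8,11,13-trien-19-ol | C[C@]1(CO)CCC[C@]2(C)c3cc(OC)ccc3CC[C@@H]12 | intermediate
4 | 12-methoxypodocarpa-8,11,13-trien-19-yl pivalate | C[C@]1(COC(=O)C(C)(C)C)CCC[C@]2(C)c3cc(OC)ccc3CC[C@@H]12 | intermediate
5 | 19-pivaloyloxy-11,12,13,14-tetranor-8,9-secopodocarpane-8,9-dioic acid | OC(=O)[C@@]1(C)CCC[C@](C)(COC(=O)C(C)(C)C)[C@@H]1CCC(=O)O | intermediate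
6 | 8-methyl ester of 5, C9 acid free | OC(=O)[C@@]1(C)CCC[C@](C)(COC(=O)C(C)(C)C)[C@@H]1CCC(=O)OC | intermediate
7 | methyl 9-hydroxy-19-pivaloyloxy-11,12,13,14-tetranor-8,9-secopodocarpan-8-oate | OC[C@@]1(C)CCC[C@](C)(COC(=O)C(C)(C)C)[C@@H]1CCC(=O)OC | intermediate
8 | methyl 9-oxo-19-pivaloyloxy-11,12,13,14-tetranor-8,9-secopodocarpan-8-oate | O=C[C@@]1(C)CCC[C@](C)(COC(=O)C(C)(C)C)[C@@H]1CCC(=O)OC | intermediate
9 | (R)-(−)-linalool | C=C[C@](C)(O)CCC=C(C)C | starting material
10 | (R)-linalool triethylsilyl ether | C=C[C@](C)(O[Si](CC)(CC)CC)CCC=C(C)C | intermediate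
11 | secondary ozonide of 10 at the 6,7-olefin (epimers at the acetal carbon) | C=C[C@](C)(O[Si](CC)(CC)CC)CCC1OOC(C)(C)O1 | intermediate
12 | (R)-4-methyl-4-(triethylsilyloxy)hex-5-enal | C=C[C@](C)(O[Si](CC)(CC)CC)CCC=O | intermediate
13 | (R)-4-methyl-4-(triethylsilyloxy)hex-5-enoic acid | C=C[C@](C)(O[Si](CC)(CC)CC)CCC(=O)O | intermediate
14 | 2-thioxopyridin-1(2H)-yl ester of 13 | C=C[C@](C)(O[Si](CC)(CC)CC)CCC(=O)On1ccccc1=S | intermediate
15 | (R)-5-iodo-3-methyl-3-(triethylsilyloxy)pent-1-ene | C=C[C@](C)(O[Si](CC)(CC)CC)CCI | intermediate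
16 | (R)-[3-methyl-3-(triethylsilyloxy)pent-4-en-1-yl]triphenylphosphonium iodide | C=C[C@](C)(O[Si](CC)(CC)CC)CC[P+](c1ccccc1)(c1ccccc1)c1ccccc1.[I-] | intermediate
17 | ylide of 16 | C=C[C@](C)(O[Si](CC)(CC)CC)CC=P(c1ccccc1)(c1ccccc1)c1ccccc1 | intermediate
18 | methyl (9Z,13R)-19-pivaloyloxy-13-(triethylsilyloxy)-17-nor-8,9-secolabda-9(11),14-dien-8-oate | C=C[C@](C)(O[Si](CC)(CC)CC)C/C=C\[C@@]1(C)CCC[C@](C)(COC(=O)C(C)(C)C)[C@@H]1CCC(=O)OC | intermediate
19 | (9Z,13R)-19-pivaloyloxy-13-(triethylsilyloxy)-17-nor-8,9-secolabda-9(11),14-dien-8-oic acid | C=C[C@](C)(O[Si](CC)(CC)CC)C/C=C\[C@@]1(C)CCC[C@](C)(COC(=O)C(C)(C)C)[C@@H]1CCC(=O)O | intermediate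
20 | Se-phenyl selenoester of 19 (key-step precursor) | C=C[C@](C)(O[Si](CC)(CC)CC)C/C=C\[C@@]1(C)CCC[C@](C)(COC(=O)C(C)(C)C)[C@@H]1CCC(=O)[Se]c2ccccc2 | intermediate
21 | C8 acyl radical from 20 | C=C[C@](C)(O[Si](CC)(CC)CC)C/C=C\[C@@]1(C)CCC[C@](C)(COC(=O)C(C)(C)C)[C@@H]1CC[C]=O | intermediate
22 | C11 alkyl radical after closure of ring B | C=C[C@](C)(O[Si](CC)(CC)CC)C[CH][C@H]1C(=O)CC[C@H]2[C@@](C)(COC(=O)C(C)(C)C)CCC[C@]12C | intermediate
23 | (13R)-19-pivaloyloxy-13-(triethylsilyloxy)-17-norlabd-14-en-8-one (key-step product) | C=C[C@](C)(O[Si](CC)(CC)CC)CC[C@H]1C(=O)CC[C@H]2[C@@](C)(COC(=O)C(C)(C)C)CCC[C@]12C | intermediate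
24 | (13R)-19-pivaloyloxy-13-(triethylsilyloxy)labda-8(17),14-diene | C=C[C@](C)(O[Si](CC)(CC)CC)CC[C@H]1C(=C)CC[C@H]2[C@@](C)(COC(=O)C(C)(C)C)CCC[C@]12C | intermediate
25 | (13R)-13-(triethylsilyloxy)labda-8(17),14-dien-19-ol | C=C[C@](C)(O[Si](CC)(CC)CC)CC[C@H]1C(=C)CC[C@H]2[C@@](C)(CO)CCC[C@]12C | intermediate
26 | tiglic acid | C/C=C(\C)C(=O)O | starting material
27 | tiglic 2,4,6-trichlorobenzoic anhydride | C/C=C(\C)C(=O)OC(=O)c1c(Cl)cc(Cl)cc1Cl | intermediate
28 | (13R)-13-(triethylsilyloxy)labda-8(17),14-dien-19-yl tiglate | C=C[C@](C)(O[Si](CC)(CC)CC)CC[C@H]1C(=C)CC[C@H]2[C@@](C)(COC(=O)/C(C)=C/C)CCC[C@]12C | intermediate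
29 | (13R)-13-hydroxylabda-8(17),14-dien-19-yl tiglate (CNP0313179.1) | C=C[C@](C)(O)CC[C@H]1C(=C)CC[C@H]2[C@@](C)(COC(=O)/C(C)=C/C)CCC[C@]12C | target

## Step count

Total step count: 20.
Longest linear sequence: 15 (steps 1–7 and 13–20).

## Steps most likely to fail

**Step 16**
- What may go wrong: attack at C9, which sits next to quaternary C10 on an unactivated olefin, may be slow. Direct reduction of the acyl radical or loss of CO could then take over. Alternatively, the closure may leak to the 7-endo mode, or the adduct radical may undergo ring expansion at low stannane level.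
- The fallback keeps the C8–C9 radical closure but makes the olefin a polarity-matched acceptor. It sets out from 15 and 8 and comes back at 23.
- Iodide 15 and PhSO2Na in DMF give the phenyl sulfone F1. Its lithio derivative (n-BuLi, THF, −78 °C) adds to aldehyde 8, and quenching with Ac2O gives the β-acetoxy sulfone F2.
- DBU eliminates acetic acid to give the vinyl sulfone ester F3. LiOH gives the vinyl sulfone acid F4, and (PhSe)2/Bu3P gives the vinyl sulfone selenoester F5.
- With Bu3SnH/AIBN the nucleophilic acyl radical adds to C9, now the β-carbon of a vinyl sulfone. The sulfonyl-stabilised C11 radical does not rearrange, and the 11-sulfonyl ketone F6 results.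
- DBU expels benzenesulfinate to give the exocyclic enone F7. Conjugate reduction with [(Ph3P)CuH]6 in wet benzene, followed by DBU equilibration of C9, gives 23.

**Step 4**
- What may go wrong: benzylic oxidation at C7, which is activated by the para methoxy group, would deactivate the ring and stop the excision. The degradation may also stall at the α-keto acid stage.
- The fallback sets out from 4 and comes back at 5. It replaces the metal-oxo oxidation by exhaustive ozonolysis of the anisole ring (O3, CH2Cl2/MeOH, −78 → 0 °C) followed by H2O2/HCO2H.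
- Ozone cleaves the ring C=C bonds by cycloaddition and does not attack benzylic C–H. The peroxide then cuts every remaining α-dicarbonyl unit down to the C8 and C9 acids. No new isolated compound is made on this path.

**Step 11**
- What may go wrong: the chain-carrying diiodomethyl radical may add to the vinyl group, the primary iodide may lose iodine under the lamp, or traces of HI may cause desilylation.
- The fallback removes the same carbon by polar chemistry. It sets out from 12 and comes back at 15.
- TBSOTf/Et3N converts 12 into the silyl enol ether F8. Ozone (Sudan Red 7B end-point, CH2Cl2/MeOH, −78 °C) cleaves the electron-rich enol double bond ahead of the vinyl group to give the nor-aldehyde F9.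
- NaBH4 reduces F9 in the same flask at low temperature to the primary alcohol F10. I2/PPh3/imidazole then gives 15.

## Further compounds

F1 | step 16 | (R)-[3-methyl-3-(triethylsilyloxy)pent-4-en-1-yl] phenyl sulfone | C=C[C@](C)(O[Si](CC)(CC)CC)CCS(=O)(=O)c1ccccc1
F2 | step 16 | methyl 9-acetoxy-11-phenylsulfonyl-19-pivaloyloxy-13-(triethylsilyloxy)-17-nor-8,9-secolabd-14-en-8-oate (mixture at C9 and C11) | C=C[C@](C)(O[Si](CC)(CC)CC)CC(C(OC(C)=O)[C@@]1(C)CCC[C@](C)(COC(=O)C(C)(C)C)[C@@H]1CCC(=O)OC)S(=O)(=O)c2ccccc2
F3 | step 16 | methyl (9E)-11-phenylsulfonyl-19-pivaloyloxy-13-(triethylsilyloxy)-17-nor-8,9-secolabda-9(11),14-dien-8-oate | C=C[C@](C)(O[Si](CC)(CC)CC)C/C(=C\[C@@]1(C)CCC[C@](C)(COC(=O)C(C)(C)C)[C@@H]1CCC(=O)OC)S(=O)(=O)c2ccccc2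
F4 | step 16 | C8 acid of F3 | C=C[C@](C)(O[Si](CC)(CC)CC)C/C(=C\[C@@]1(C)CCC[C@](C)(COC(=O)C(C)(C)C)[C@@H]1CCC(=O)O)S(=O)(=O)c2ccccc2
F5 | step 16 | Se-phenyl selenoester of F4 | C=C[C@](C)(O[Si](CC)(CC)CC)C/C(=C\[C@@]1(C)CCC[C@](C)(COC(=O)C(C)(C)C)[C@@H]1CCC(=O)[Se]c2ccccc2)S(=O)(=O)c3ccccc3
F6 | step 16 | 11-phenylsulfonyl-19-pivaloyloxy-13-(triethylsilyloxy)-17-norlabd-14-en-8-one (mixture at C11) | C=C[C@](C)(O[Si](CC)(CC)CC)CC([C@H]1C(=O)CC[C@H]2[C@@](C)(COC(=O)C(C)(C)C)CCC[C@]12C)S(=O)(=O)c3ccccc3
F7 | step 16 | 19-pivaloyloxy-13-(triethylsilyloxy)-17-norlabda-9(11),14-dien-8-one (C12 cis to C8) | C=C[C@](C)(O[Si](CC)(CC)CC)C/C=C1\C(=O)CC[C@H]2[C@@](C)(COC(=O)C(C)(C)C)CCC[C@]12C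
F0 | step 4 | none | none
F8 | step 11 | tert-butyldimethylsilyl enol ether of 12 (mainly Z) | C=C[C@](C)(O[Si](CC)(CC)CC)C/C=C\O[Si](C)(C)C(C)(C)C
F9 | step 11 | (R)-3-methyl-3-(triethylsilyloxy)pent-4-enal | C=C[C@](C)(O[Si](CC)(CC)CC)CC=O
F10 | step 11 | (R)-3-methyl-3-(triethylsilyloxy)pent-4-en-1-ol | C=C[C@](C)(O[Si](CC)(CC)CC)CCO
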